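## Structural features

The target is a flavonol: a benzo-γ-pyrone (rings A and C) with a 4-hydroxyphenyl ring B on C2, a hydroxyl on C3 and the carbonyl at C4. Ring A is fully substituted: oxygen on C5, C7 and C8a (the last is the pyrone oxygen O1), 3-methylbut-2-enyl (prenyl) chains on C6 and C8, and the C4 carbonyl on C4a. There is no stereocentre and no stereogenic double bond, so the problem is one of regiochemistry and functional-group tolerance only. The fragile parts are the two trisubstituted prenyl alkenes, each flanked by phenolic hydroxyls that trap the tertiary cation formed under acid as a dimethylchroman, and the electron-rich polyphenol/3-hydroxypyrone array, which oxidizes in basic aerated media. Hydrogenolysis, strong Lewis acids and electrophilic oxidants are therefore excluded late in the route. The real difficulty is placing two C-prenyl groups on C6 and C8 of a phloroglucinol nucleus, where direct alkylation competes between oxygen and three equivalent carbons and over-alkylates. The key step uses the alternation on ring A (oxygen on C5, C7, C8a; carbon chains on C6, C8; hydrogen on C4a). A 3-siloxy-4-alkylcyclobutenone supplies C4a, C5, C6 and C7, and a 1-siloxyalkyne supplies C8 and C8a, merged by a Danheiser benzannulation.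

## Logic of the disconnections

34 ⇒ 33. The two O–CH2 acetal bonds on O3 and O4′ are cut last. These oxygens arrive with the ring C/ring B fragment and must be masked while it is assembled; the ring A hydroxyls are never protected. The final step then changes no skeletal bond. It demands an acetal cleavage mild enough to leave both prenyl alkenes, each next to a free phenol, unprotonated.

33 ⇒ 23 + 30. Ring C is opened at C4a–C4 and O1–C2. This returns ring A as 23, whose single unsubstituted carbon lies between two symmetry-equivalent hydroxyls, so only one chromenone can form. It puts C2, C3 with its oxygen, C4 and ring B into 30 at the final oxidation level. The forward step must acylate carbon, not oxygen, and dehydrate without acid, in a thermal condensation short enough for the prenyl groups to survive.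

30 ⇒ 29 ⇒ 25 + 27, with 25 ⇒ 24 and 27 ⇒ 26. The C2–C3 bond (flavone labels) is cut as an aldol bond after lowering C2 to the alcohol level, and the acetal groups are removed from each half. Aldol addition then oxidation is preferred to a direct ester condensation because an electron-rich benzoate is a poor acyl acceptor and the two-carbon ester would self-condense. The pieces are stock two-carbon and seven-carbon compounds. No stereocontrol is needed, since both new centres are erased later.

23 ⇒ 22. Two O–Si bonds are restored. The silyl groups are the form in which two of the three ring A oxygens leave the annulation, so the oxidizable triol is released only when needed. The forward step needs buffered fluoride and exclusion of air.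

22 ⇒ 12 + 17 (key). Ring A is cut at C7–C8 and C4a–C8a; C6–C7 is opened and re-closed on the way. Every ring A substituent then sits on a small precursor: O7 is the carbonyl of 12, O5 its siloxy group, the C6 prenyl is on its saturated carbon and C4a is its unsubstituted alkene carbon; O8a and the C8 prenyl are on the two alkyne carbons of 17. A hexasubstituted benzene becomes a four-membered ring and an alkyne, each carrying one prenyl group, and no aromatic substitution is needed. The (2+2) union must join the ketene carbon to the alkyne carbon remote from oxygen, and the temperature must stay below that at which the silyl ynol ether rearranges.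

12 ⇒ 6 + 10 (through 11), 6 ⇒ 5 ⇒ 4 ⇒ 1 + 2, 10 ⇒ 7. The four-membered ring is cut at C5–C6 and at the transient C4a–C7 bond (flavone labels), giving a monoalkylketene and the parent silyl ynol ether. The ketene chain is traced through acid chloride, acid and ester to a [3,3] shift that forms the bond between the α- and β-carbons of the ester. 10 is traced to a heterocycle whose base-induced fragmentation releases the two-carbon ynolate. The forward steps demand a low stationary concentration of ketene and silylation of the ynolate at oxygen, not carbon.

17 ⇒ 14 ⇒ 13. One carbon is excised between the oxygen-bearing alkyne carbon and the allylic methylene: an ester homologation stopped at the ynolate and trapped on oxygen. Prenyl group and both alkyne carbons come from a six-carbon acid and a one-carbon unit. The esterification and the base sequence must not move the β,γ-double bond.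

## Other disconnections considered

Alternative 1: The cut is at the C2″=C3″ double bond of each prenyl group, leaving allyl groups on C6 and C8.
- Forward step: 6,8-diallylkaempferol tetraacetate A2, reached from purchasable kaempferol A1 by O-allylation/Claisen cycles and acetylation, would undergo double cross-metathesis with excess 2-methylbut-2-ene A3 under second-generation Grubbs catalyst, (H2IMes)(PCy3)Cl2Ru=CHPh. This would give 6,8-diprenylkaempferol tetraacetate A4; mild methanolysis of the acetates would finish.
- In favour: the whole flavonol skeleton is bought; allyl-to-prenyl cross-metathesis on allylarenes is highly dependable; the acetates keep the phenols off the ruthenium carbene; the last deprotection is basic, so chroman formation is not an issue.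
- Against: the key step builds no bond of the nucleus. The hard problem moves into two aromatic Claisen rearrangements whose C6/C8 orientation, and the allylation of the hydrogen-bonded 5-hydroxyl, must be controlled; allyl-to-propenyl migration under ruthenium is a further risk.
- Comparison: on structure the chosen plan fixes both prenyl positions by construction, whereas this one relies on regioselective rearrangements. Mechanistically it is a catalytic (2+2)/retro-(2+2) sequence at a metal carbene under mild conditions, against a thermal pericyclic cascade. On step economy and on precedent for the key step this alternative is the better plan, and its endgame is gentler; the chosen plan is preferred only for its unambiguous regiochemistry.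

Alternative 2: The cut removes ring C across C8a–O1, C4a–C4 and O1–C2.
- Forward step: CsF would release the ring A aryne from 3,5-bis(methoxymethoxy)-2,4-bis(3-methylbut-2-enyl)-6-(trimethylsilyl)phenyl trifluoromethanesulfonate A5. The carboxylate of 3-[4-(methoxymethoxy)phenyl]prop-2-ynoic acid A6 would add at C8a, the C4a aryl anion would take the acyl carbon, and the phenoxide would close onto the ynone to give 5,7,4′-tris-O-(methoxymethyl)-6,8-diprenylapigenin A7.
- In favour: ring C closes in one mild operation, and the addition should be oriented correctly, since a nucleophile adds to a 3-alkoxyaryne at the carbon remote from the alkoxy group, here C8a.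
- Against: A7 has hydrogen on C3, so a C3 hydroxylation must follow, and the usual epoxidizing reagents would attack the prenyl groups. Three acetals, two on oxygens next to prenyl groups, must then be removed by acid. A5 is a hexasubstituted benzene that still contains the C6/C8 problem and needs an ortho-silyl triflate installed.
- Comparison: it is better than the chosen plan in the mildness of ring C closure and equal in needing a final acid deprotection. It is weaker in oxidation level (no oxygen on C3), in precursor length, and in leaving ring A unsolved; ring A from the benzannulation could feed it, but triflation, silylation and C3 oxidation would make it longer.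

Alternative 3: The cut is at C4a–C4 and C4–C3, with carbon monoxide A9 supplying C4.
- Forward step: 2-iodo-1,3,5-tris(methoxymethoxy)-4,6-bis(3-methylbut-2-enyl)benzene A8, A9 and the enolate of 2-(methoxymethoxy)-1-[4-(methoxymethoxy)phenyl]ethan-1-one A10 would couple under Pd(dba)2 (zerovalent palladium) and Xantphos (4,5-bis(diphenylphosphino)-9,9-dimethylxanthene). This would give the open 1,3-diketone A11; acid would then remove the acetals and cyclodehydrate.
- In favour: convergent, correct oxidation level including the C3 oxygen, moderate temperature, and a last step that does two jobs.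
- Against: the iodide is electron-rich and flanked by two ortho acetal oxygens, so carbon monoxide insertion and coupling with a hindered α-alkoxy enolate are demanding. The prenyl alkenes could engage acyl- or hydridopalladium intermediates. Five acetals must be cleaved next to prenyl groups, more exposure than the two of the chosen plan. A8 presupposes the diprenylated phloroglucinol, which this alternative does not provide.
- Comparison: it equals the chosen plan in convergence and is better in the thermal mildness of the C4a–C4 bond formation. It is complementary, not competing, since ring A could come from the benzannulation, at the cost of three steps after ring A (iodination, protection, coupling) against one.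

Key step: step 8

Remark: atom labels (O1, C2–C8a, primes for ring B) are those of the flavone throughout; 12 is carried as the racemate because its one stereocentre becomes the aromatic carbon C6 in step 8.
Remark: 12, 17 and 22 agree atom by atom with the annulation mechanism and needed no correction. The plan lacked a source for 10, which step 4 supplies; the ring C fragment is made by aldol addition and oxidation (steps 12 and 13).

## Route

Step 1
Reactants: 1 2-methylbut-3-en-2-ol; 2 triethyl orthoacetate
Product: 4 ethyl 5-methylhex-4-enoate, via ketene acetal 3 (not isolated)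
Conditions: MeC(OEt)3 (excess), EtCO2H (cat.), 140 °C, EtOH distilled off
Reagents that add atoms: none
Why: Johnson–Claisen rearrangement: acid-catalysed orthoester exchange and loss of ethanol give ketene acetal 3, whose chair [3,3] shift forms the C2–C3 bond of the ester and the trisubstituted alkene; no stereocentre arises.

Step 2
Reactants: 4 ethyl 5-methylhex-4-enoate
Product: 5 5-methylhex-4-enoic acid
Conditions: NaOH, EtOH/H2O, rt; cold dilute HCl to pH 3
Reagents that add atoms: sodium hydroxide, [Na+].[OH-]
Why: Ester saponification; the acidification is done cold and dilute so the alkene is not protonated toward the δ-lactone.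

Step 3
Reactants: 5 5-methylhex-4-enoic acid
Product: 6 5-methylhex-4-enoyl chloride
Conditions: (COCl)2, DMF (cat.), CH2Cl2, 0 °C → rt; used crude
Reagents that add atoms: oxalyl chloride, ClC(=O)C(=O)Cl
Why: Acid chloride formation through the chloroiminium species from DMF; low temperature and gas evolution keep hydrogen chloride from adding to the alkene.

Step 4
Reactants: 7 3-phenylisoxazole
Product: 10 (ethynyloxy)triisopropylsilane, via 5-lithioisoxazole 8 (not isolated), via lithium ethynolate 9 (not isolated)
Conditions: n-BuLi, THF, −78 °C; warm to 0 °C; i-Pr3SiOTf, −78 °C → rt; distilled, kept cold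
Reagents that add atoms: triisopropylsilyl trifluoromethanesulfonate, CC(C)[Si](OS(=O)(=O)C(F)(F)F)(C(C)C)C(C)C
Why: A 3-substituted isoxazole is lithiated at C5, and on warming 8 fragments in a six-electron process into benzonitrile and ynolate 9, a known entry to ynolates. Silylation of an ynolate with a bulky, hard silyl electrophile takes place on oxygen and gives the silyl ynol ether.

Step 5
Reactants: 6 5-methylhex-4-enoyl chloride; 10 (ethynyloxy)triisopropylsilane
Product: 12 rac-4-(3-methylbut-2-enyl)-3-(triisopropylsiloxy)cyclobut-2-en-1-one, via prenylketene 11 (not isolated)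
Conditions: Et3N, CH2Cl2, 0 °C → rt, 6 added slowly
Reagents that add atoms: none
Why: Dehydrochlorination gives aldoketene 11, which undergoes the ketene–ynol ether (2+2) cycloaddition; the nucleophilic CH terminus of 10 bonds to the ketene carbonyl carbon, which gives the 3-siloxy-4-alkyl pattern. Slow addition keeps the ketene concentration low against dimerization; the new stereocentre is formed racemic and is lost in step 8.

Step 6
Reactants: 13 4-methylpent-3-enoic acid
Product: 14 ethyl 4-methylpent-3-enoate
Conditions: EtI, K2CO3, DMF, rt
Reagents that add atoms: iodoethane, CCI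
Why: Carboxylate O-alkylation (SN2); acid-free conditions avoid lactonization and migration of the β,γ-double bond that a Fischer esterification would risk.

Step 7
Reactants: 14 ethyl 4-methylpent-3-enoate
Product: 17 5-methyl-1-(triisopropylsiloxy)hex-4-en-1-yne, via dibromoenolate 15 (not isolated), via lithium ynolate 16 (not isolated)
Conditions: CH2Br2, lithium 2,2,6,6-tetramethylpiperidide, THF, −78 °C; LiN(SiMe3)2; n-BuLi, −78 °C → rt; i-Pr3SiCl, −78 °C → rt
Reagents that add atoms: dibromomethane, BrCBr; chlorotriisopropylsilane, CC(C)[Si](Cl)(C(C)C)C(C)C
Why: Kowalski ester homologation stopped at the ynolate: dibromomethyllithium adds to the ester, enolization gives 15, and bromine–lithium exchange with 1,2-shift of the allylic CH2 group gives 16. The bulky chlorosilane traps 16 on oxygen, the standard route to triisopropylsilyl ynol ethers.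

Step 8
Reactants: 12 rac-4-(3-methylbut-2-enyl)-3-(triisopropylsiloxy)cyclobut-2-en-1-one; 17 5-methyl-1-(triisopropylsiloxy)hex-4-en-1-yne
Product: 22 2,6-bis(3-methylbut-2-enyl)-3,5-bis(triisopropylsiloxy)phenol, via siloxyvinylketene 18 (not isolated), via vinylcyclobutenone 19 (not isolated), via dienylketene 20 (not isolated), via cyclohexadienone 21 (not isolated)
Conditions: PhMe, 80 °C → 110 °C, Ar, 17 in slight excess
Reagents that add atoms: none
Why: Thermal conrotatory four-electron opening of 12 gives siloxyvinylketene 18, the alkyl-bearing terminus rotating outward. Alkyne 17 adds to the ketene C=C bond of 18 in a (2+2) cycloaddition in which its carbon remote from oxygen, the nucleophilic terminus, bonds to the ketene carbonyl carbon; this creates C7–C8 and C4a–C8a and gives 19. A second, reversible four-electron opening gives dienylketene 20, and ring A closes by thermal disrotatory six-electron electrocyclization between the ketene carbon and the prenyl-bearing diene terminus (re-forming C6–C7) to dienone 21, which tautomerizes to 22 with gain of aromaticity. The closest known reaction is the Danheiser benzannulation of cyclobutenones with siloxyalkynes; the 3-siloxy-4-alkyl partner extends it from a resorcinol to a phloroglucinol pattern. No stereocentre survives, since the centres of 12, 19 and 21 all become aromatic carbons. The selectivity required is the orientation of the (2+2) step, secured by the oxygen-induced polarization of 17. The isolated prenyl alkenes are poor partners for a ketene and should not compete, and the phenol of 22, flanked by two prenyl groups, is too hindered to be acylated efficiently by 18.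

Step 9
Reactants: 22 2,6-bis(3-methylbut-2-enyl)-3,5-bis(triisopropylsiloxy)phenol
Product: 23 2,4-bis(3-methylbut-2-enyl)benzene-1,3,5-triol
Conditions: Bu4NF, AcOH, THF, 0 °C, Ar; used at once
Reagents that add atoms: none
Why: Fluoride cleavage of two aryl silyl ethers; acetic acid buffering and exclusion of air protect the readily oxidized phloroglucinolate.

Step 10
Reactants: 24 ethyl 2-hydroxyacetate
Product: 25 ethyl 2-(methoxymethoxy)acetate
Conditions: MeOCH2Cl, i-Pr2NEt, CH2Cl2, 0 °C → rt
Reagents that add atoms: chloromethyl methyl ether, COCCl
Why: O-alkylation of the alcohol by the chloromethyl ether under amine base, the standard formation of a methoxymethyl ether.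

Step 11
Reactants: 26 4-hydroxybenzaldehyde
Product: 27 4-(methoxymethoxy)benzaldehyde
Conditions: MeOCH2Cl, i-Pr2NEt, CH2Cl2, 0 °C → rt
Reagents that add atoms: chloromethyl methyl ether, COCCl
Why: O-alkylation of the phenol by the chloromethyl ether, the standard formation of an aryl methoxymethyl ether.

Step 12
Reactants: 25 ethyl 2-(methoxymethoxy)acetate; 27 4-(methoxymethoxy)benzaldehyde
Product: 29 ethyl 3-hydroxy-2-(methoxymethoxy)-3-[4-(methoxymethoxy)phenyl]propanoate (racemic mixture of diastereomers), via lithium enolate 28 (not isolated)
Conditions: LiN(i-Pr)2, THF, −78 °C; 27; AcOH, −78 °C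
Reagents that add atoms: none
Why: Aldol addition of a lithium α-alkoxy ester enolate to an aromatic aldehyde. The two new stereocentres are formed without control and need none: C3 is oxidized in step 13 and C2 becomes an sp2 carbon of the pyrone.

Step 13
Reactants: 29 ethyl 3-hydroxy-2-(methoxymethoxy)-3-[4-(methoxymethoxy)phenyl]propanoate
Product: 30 ethyl 2-(methoxymethoxy)-3-[4-(methoxymethoxy)phenyl]-3-oxopropanoate (racemic, configurationally labile)
Conditions: Dess–Martin periodinane (1.2 equiv), CH2Cl2, 0 °C → rt
Reagents that add atoms: none
Why: Dess–Martin oxidation of a secondary benzylic alcohol to the ketone under near-neutral conditions that leave both acetals intact; the remaining centre is enolizable and irrelevant.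

Step 14
Reactants: 23 2,4-bis(3-methylbut-2-enyl)benzene-1,3,5-triol; 30 ethyl 2-(methoxymethoxy)-3-[4-(methoxymethoxy)phenyl]-3-oxopropanoate
Product: 33 5,7-dihydroxy-3-(methoxymethoxy)-2-[4-(methoxymethoxy)phenyl]-6,8-bis(3-methylbut-2-enyl)-4H-chromen-4-one, via aroylketene 31 (not isolated), via diketone 32 (not isolated)
Conditions: 30 (1.5 equiv), no solvent, Ar, 240 °C (microwave), 10 min
Reagents that add atoms: none
Why: Mentzer pyrone synthesis: 30 loses ethanol thermally to aroylketene 31, which acylates the only free ring carbon of 23 (C4a) to give diketone 32. One of the two equivalent flanking hydroxyls then adds to the aryl ketone and water is lost, closing the γ-pyrone; the symmetry of 23 leaves no regiochemical choice, and no acid is present.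

Step 15
Reactants: 33 5,7-dihydroxy-3-(methoxymethoxy)-2-[4-(methoxymethoxy)phenyl]-6,8-bis(3-methylbut-2-enyl)-4H-chromen-4-one
Product: 34 6,8-diprenylkaempferol, 3,5,7-trihydroxy-2-(4-hydroxyphenyl)-6,8-bis(3-methylbut-2-enyl)-4H-chromen-4-one
Conditions: HCl (3 M aq.), MeOH, 40 °C, Ar
Reagents that add atoms: none
Why: Acid-catalysed acetal exchange to methanol frees O3 and O4′; methoxymethyl ethers of prenylated flavonoids are routinely cleaved this way, and moderate temperature limits protonation of the prenyl alkenes.

## Compound list

1 | 2-methylbut-3-en-2-ol | CC(C)(O)C=C | starting material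
2 | triethyl orthoacetate | CCOC(C)(OCC)OCC | starting material
3 | 1-ethoxy-1-[(2-methylbut-3-en-2-yl)oxy]ethene | C=C(OCC)OC(C)(C)C=C | intermediate (not isolated)
4 | ethyl 5-methylhex-4-enoate | CCOC(=O)CCC=C(C)C | intermediate
5 | 5-methylhex-4-enoic acid | CC(C)=CCCC(=O)O | intermediate
6 | 5-methylhex-4-enoyl chloride | CC(C)=CCCC(=O)Cl | intermediate
7 | 3-phenylisoxazole | c1ccc(cc1)-c1ccon1 | starting material
8 | 5-lithio-3-phenylisoxazole | [Li]c1cc(-c2ccccc2)no1 | intermediate (not isolated)
9 | lithium ethynolate | [Li+].[O-]C#C | intermediate (not isolated)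
10 | (ethynyloxy)triisopropylsilane | C#CO[Si](C(C)C)(C(C)C)C(C)C | intermediate
11 | 5-methylhexa-1,4-dien-1-one (prenylketene) | CC(C)=CCC=C=O | intermediate (not isolated)
12 | rac-4-(3-methylbut-2-enyl)-3-(triisopropylsiloxy)cyclobut-2-en-1-one | CC(C)=CCC1C(=O)C=C1O[Si](C(C)C)(C(C)C)C(C)C | intermediate
13 | 4-methylpent-3-enoic acid | CC(C)=CCC(=O)O | starting material
14 | ethyl 4-methylpent-3-enoate | CCOC(=O)CC=C(C)C | intermediate
15 | lithium 1,1-dibromo-5-methylhexa-1,4-dien-2-olate | [Li+].[O-]C(CC=C(C)C)=C(Br)Br | intermediate (not isolated)
16 | lithium 5-methylhex-4-en-1-yn-1-olate | [Li+].[O-]C#CCC=C(C)C | intermediate (not isolated)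
17 | 5-methyl-1-(triisopropylsiloxy)hex-4-en-1-yne | CC(C)=CCC#CO[Si](C(C)C)(C(C)C)C(C)C | intermediate
18 | (3Z)-7-methyl-3-(triisopropylsiloxy)octa-1,3,6-trien-1-one | O=C=C/C(O[Si](C(C)C)(C(C)C)C(C)C)=C/CC=C(C)C | intermediate (not isolated)
19 | rac-4-[(1Z)-5-methyl-1-(triisopropylsiloxy)hexa-1,4-dien-1-yl]-2-(3-methylbut-2-enyl)-3-(triisopropylsiloxy)cyclobut-2-en-1-one | CC(C)=CCC1=C(O[Si](C(C)C)(C(C)C)C(C)C)C(C1=O)/C(O[Si](C(C)C)(C(C)C)C(C)C)=C/CC=C(C)C | intermediate (not isolated)
20 | (3E,5Z)-9-methyl-2-(3-methylbut-2-enyl)-3,5-bis(triisopropylsiloxy)deca-1,3,5,8-tetraen-1-one | O=C=C(CC=C(C)C)/C(O[Si](C(C)C)(C(C)C)C(C)C)=C\C(O[Si](C(C)C)(C(C)C)C(C)C)=C\CC=C(C)C | intermediate (not isolated)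
21 | rac-2,6-bis(3-methylbut-2-enyl)-3,5-bis(triisopropylsiloxy)cyclohexa-2,4-dien-1-one | CC(C)=CCC1C(=O)C(CC=C(C)C)=C(O[Si](C(C)C)(C(C)C)C(C)C)C=C1O[Si](C(C)C)(C(C)C)C(C)C | intermediate (not isolated)
22 | 2,6-bis(3-methylbut-2-enyl)-3,5-bis(triisopropylsiloxy)phenol | CC(C)=CCc1c(O)c(CC=C(C)C)c(O[Si](C(C)C)(C(C)C)C(C)C)cc1O[Si](C(C)C)(C(C)C)C(C)C | intermediate
23 | 2,4-bis(3-methylbut-2-enyl)benzene-1,3,5-triol | CC(C)=CCc1c(O)cc(O)c(CC=C(C)C)c1O | intermediate
24 | ethyl 2-hydroxyacetate (ethyl glycolate) | CCOC(=O)CO | starting material
25 | ethyl 2-(methoxymethoxy)acetate | CCOC(=O)COCOC | intermediate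
26 | 4-hydroxybenzaldehyde | O=Cc1ccc(O)cc1 | starting material
27 | 4-(methoxymethoxy)benzaldehyde | COCOc1ccc(C=O)cc1 | intermediate
28 | lithium 1-ethoxy-2-(methoxymethoxy)ethen-1-olate | [Li+].CCOC([O-])=COCOC | intermediate (not isolated)
29 | ethyl 3-hydroxy-2-(methoxymethoxy)-3-[4-(methoxymethoxy)phenyl]propanoate (racemic, both diastereomers) | CCOC(=O)C(OCOC)C(O)c1ccc(OCOC)cc1 | intermediate
30 | ethyl 2-(methoxymethoxy)-3-[4-(methoxymethoxy)phenyl]-3-oxopropanoate (racemic, labile) | CCOC(=O)C(OCOC)C(=O)c1ccc(OCOC)cc1 | intermediate
31 | 2-(methoxymethoxy)-3-[4-(methoxymethoxy)phenyl]-3-oxoprop-1-en-1-one | COCOC(=C=O)C(=O)c1ccc(OCOC)cc1 | intermediate (not isolated)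
32 | 2-(methoxymethoxy)-1-[4-(methoxymethoxy)phenyl]-3-[2,4,6-trihydroxy-3,5-bis(3-methylbut-2-enyl)phenyl]propane-1,3-dione (labile at C2) | COCOC(C(=O)c1ccc(OCOC)cc1)C(=O)c1c(O)c(CC=C(C)C)c(O)c(CC=C(C)C)c1O | intermediate (not isolated)
33 | 5,7-dihydroxy-3-(methoxymethoxy)-2-[4-(methoxymethoxy)phenyl]-6,8-bis(3-methylbut-2-enyl)-4H-chromen-4-one | CC(C)=CCc1c(O)c(CC=C(C)C)c2oc(-c3ccc(OCOC)cc3)c(OCOC)c(=O)c2c1O | intermediate
34 | 6,8-diprenylkaempferol | CC(C)=CCc1c(O)c(CC=C(C)C)c2oc(-c3ccc(O)cc3)c(O)c(=O)c2c1O | target

## Step count and least certain steps

Total step count: 15. Longest linear sequence: 8 steps (steps 1, 2, 3, 5, 8, 9, 14, 15).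

Step 8 (key step). The annulation has no precedent with a 3-siloxy-4-alkylcyclobutenone. The likely failures are loss of the siloxyvinylketene by dimerization or by a 1,5-hydrogen shift before it meets the alkyne, prototropic drift of 12 toward its conjugated isomer, and slow oxygen-to-carbon silyl migration in 17 at the reaction temperature. Prototropic drift alone would not be fatal, because the conjugated isomer F4 would lead through F5 to the same triol 23. The fallback abandons the pericyclic construction of ring A and sets out from 1. Aqueous HBr converts 1 by allylic transposition into 1-bromo-3-methylbut-2-ene F1, and purchased benzene-1,3,5-triol is C-alkylated with two equivalents of F1 in cold aqueous KOH. The 2,4-dialkylated triol is separated from mono- and trialkylated material by chromatography, and the route is rejoined at 23. This is known chemistry but statistical, so it would serve only to secure material.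

Step 4. The parent ynolate is ambident and unhindered at carbon, so silylation at carbon (giving a silylketene), later migration of silicon from oxygen to carbon, and evaporative loss of the small product are all plausible; this exact preparation of 10 is an extrapolation from substituted ynolates. The fallback sets out from 6 and avoids 10 altogether:
- 6 is added slowly to ethoxyacetylene and Et3N to give 3-ethoxy-4-(3-methylbut-2-enyl)cyclobut-2-en-1-one F2.
- Cold dilute HCl hydrolyses the vinylogous ester, and the dione rests as its enol 3-hydroxy-2-(3-methylbut-2-enyl)cyclobut-2-en-1-one F3.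
- i-Pr3SiCl and Et3N give 2-(3-methylbut-2-enyl)-3-(triisopropylsiloxy)cyclobut-2-en-1-one F4, the conjugated isomer of 12 and a cyclobutenone with an unsubstituted C4, the best-precedented class for this annulation.
- Heating F4 with 17 gives 2,4-bis(3-methylbut-2-enyl)-3,5-bis(triisopropylsiloxy)phenol F5, an isomer of 22 with the ring hydrogen ortho to the free hydroxyl.
- Fluoride cleavage of F5 gives the same triol, and the route is rejoined at 23.

The price is that steps 4, 5 and 8 are replaced and 12 and 22 are not passed through.

Step 14. At 240 °C a prenyl group may close onto a neighbouring hydroxyl, the acetals may be cleaved thermally, and ester exchange at oxygen may outrun C-acylation and lead to oligomers. The fallback sets out from 23 and builds ring C stepwise at low temperature: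
- NaH and MeOCH2Cl give 1,3,5-tris(methoxymethoxy)-2,4-bis(3-methylbut-2-enyl)benzene F6.
- n-BuLi lithiates the ring carbon between two acetal oxygens, and addition to ester 25 gives 2-(methoxymethoxy)-1-[2,4,6-tris(methoxymethoxy)-3,5-bis(3-methylbut-2-enyl)phenyl]ethan-1-one F7.
- The lithium enolate of F7 (LiN(SiMe3)2) adds to 27 to give 3-hydroxy-2-(methoxymethoxy)-3-[4-(methoxymethoxy)phenyl]-1-[2,4,6-tris(methoxymethoxy)-3,5-bis(3-methylbut-2-enyl)phenyl]propan-1-one F8.
- Dess–Martin oxidation gives 2-(methoxymethoxy)-1-[4-(methoxymethoxy)phenyl]-3-[2,4,6-tris(methoxymethoxy)-3,5-bis(3-methylbut-2-enyl)phenyl]propane-1,3-dione F9, the same structure as A11.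
- HCl in MeOH removes all five acetals and cyclodehydrates, and the route is rejoined at 34.

Step 15. Protonation of a prenyl alkene and capture of the tertiary cation by the ortho hydroxyl (chroman ring closure) may compete with acetal cleavage. The fallback sets out from 33 and avoids Brønsted acid. Me3SiOTf with 2,2′-bipyridyl in CH2Cl2 at 0 °C transfers the methoxymethyl carbons to the bipyridyl and silylates every oxygen, giving 3,5,7-tris(trimethylsiloxy)-2-[4-(trimethylsiloxy)phenyl]-6,8-bis(3-methylbut-2-enyl)-4H-chromen-4-one F10. Neutral hydrolysis of F10 with water then rejoins the route at 34.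

## Further compounds

F1 | step 8 | 1-bromo-3-methylbut-2-ene | CC(C)=CCBr
F2 | step 4 | rac-3-ethoxy-4-(3-methylbut-2-enyl)cyclobut-2-en-1-one | CCOC1=CC(=O)C1CC=C(C)C
F3 | step 4 | 3-hydroxy-2-(3-methylbut-2-enyl)cyclobut-2-en-1-one | CC(C)=CCC1=C(O)CC1=O
F4 | step 4 | 2-(3-methylbut-2-enyl)-3-(triisopropylsiloxy)cyclobut-2-en-1-one | CC(C)=CCC1=C(O[Si](C(C)C)(C(C)C)C(C)C)CC1=O
F5 | step 4 | 2,4-bis(3-methylbut-2-enyl)-3,5-bis(triisopropylsiloxy)phenol | Oc1cc(O[Si](C(C)C)(C(C)C)C(C)C)c(CC=C(C)C)c(O[Si](C(C)C)(C(C)C)C(C)C)c1CC=C(C)C
F6 | step 14 | 1,3,5-tris(methoxymethoxy)-2,4-bis(3-methylbut-2-enyl)benzene | COCOc1cc(OCOC)c(CC=C(C)C)c(OCOC)c1CC=C(C)C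
F7 | step 14 | 2-(methoxymethoxy)-1-[2,4,6-tris(methoxymethoxy)-3,5-bis(3-methylbut-2-enyl)phenyl]ethan-1-one | COCOCC(=O)c1c(OCOC)c(CC=C(C)C)c(OCOC)c(CC=C(C)C)c1OCOC
F8 | step 14 | 3-hydroxy-2-(methoxymethoxy)-3-[4-(methoxymethoxy)phenyl]-1-[2,4,6-tris(methoxymethoxy)-3,5-bis(3-methylbut-2-enyl)phenyl]propan-1-one (racemic, both diastereomers) | COCOC(C(O)c1ccc(OCOC)cc1)C(=O)c1c(OCOC)c(CC=C(C)C)c(OCOC)c(CC=C(C)C)c1OCOC
F9 | step 14 | 2-(methoxymethoxy)-1-[4-(methoxymethoxy)phenyl]-3-[2,4,6-tris(methoxymethoxy)-3,5-bis(3-methylbut-2-enyl)phenyl]propane-1,3-dione (labile at C2) | COCOC(C(=O)c1ccc(OCOC)cc1)C(=O)c1c(OCOC)c(CC=C(C)C)c(OCOC)c(CC=C(C)C)c1OCOC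
F10 | step 15 | 3,5,7-tris(trimethylsiloxy)-2-[4-(trimethylsiloxy)phenyl]-6,8-bis(3-methylbut-2-enyl)-4H-chromen-4-one | CC(C)=CCc1c(O[Si](C)(C)C)c(CC=C(C)C)c2oc(-c3ccc(O[Si](C)(C)C)cc3)c(O[Si](C)(C)C)c(=O)c2c1O[Si](C)(C)C
A1 | alternative 1 | kaempferol | O=c1c(O)c(-c2ccc(O)cc2)oc2cc(O)cc(O)c12
A2 | alternative 1 | 6,8-diallylkaempferol tetraacetate | C=CCc1c(OC(C)=O)c(CC=C)c2oc(-c3ccc(OC(C)=O)cc3)c(OC(C)=O)c(=O)c2c1OC(C)=O
A3 | alternative 1 | 2-methylbut-2-ene | CC=C(C)C
A4 | alternative 1 | 6,8-diprenylkaempferol tetraacetate | CC(C)=CCc1c(OC(C)=O)c(CC=C(C)C)c2oc(-c3ccc(OC(C)=O)cc3)c(OC(C)=O)c(=O)c2c1OC(C)=O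
A5 | alternative 2 | 3,5-bis(methoxymethoxy)-2,4-bis(3-methylbut-2-enyl)-6-(trimethylsilyl)phenyl trifluoromethanesulfonate | COCOc1c(CC=C(C)C)c(OCOC)c(CC=C(C)C)c(OS(=O)(=O)C(F)(F)F)c1[Si](C)(C)C
A6 | alternative 2 | 3-[4-(methoxymethoxy)phenyl]prop-2-ynoic acid | COCOc1ccc(C#CC(=O)O)cc1
A7 | alternative 2 | 5,7,4′-tris-O-(methoxymethyl)-6,8-diprenylapigenin | COCOc1ccc(-c2cc(=O)c3c(OCOC)c(CC=C(C)C)c(OCOC)c(CC=C(C)C)c3o2)cc1
A8 | alternative 3 | 2-iodo-1,3,5-tris(methoxymethoxy)-4,6-bis(3-methylbut-2-enyl)benzene | COCOc1c(I)c(OCOC)c(CC=C(C)C)c(OCOC)c1CC=C(C)C
A9 | alternative 3 | carbon monoxide | [C-]#[O+]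
A10 | alternative 3 | 2-(methoxymethoxy)-1-[4-(methoxymethoxy)phenyl]ethan-1-one | COCOCC(=O)c1ccc(OCOC)cc1
A11 | alternative 3 | 2-(methoxymethoxy)-1-[4-(methoxymethoxy)phenyl]-3-[2,4,6-tris(methoxymethoxy)-3,5-diprenylphenyl]propane-1,3-dione (labile at C2) | COCOC(C(=O)c1ccc(OCOC)cc1)C(=O)c1c(OCOC)c(CC=C(C)C)c(OCOC)c(CC=C(C)C)c1OCOC
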